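## Retrosynthetic overview
1. Guangsangon N is the [4+2] adduct of the (2S)-flavanone-bearing (E)-1-aryl-3-methylbutadiene **11** and morachalcone A (**14**). A Diels–Alderase (pericyclase) forms the cyclohexene last and sets all three of its stereocenters.
2. Diene **11** comes from Stille coupling of the (2S)-5′-iodoflavanone **7** with the (E)-dienylstannane **9**, followed by MOM removal.
3. The flavanone ring, and with it the first stereocenter C2 (S), is formed by catalytic asymmetric intramolecular oxa-Michael cyclisation of the 2′-hydroxychalcone **6**. **6** comes from a Claisen–Schmidt condensation of the iodo-aldehyde **3** and the acetophenone **5**.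
4. Morachalcone A (**14**) comes from Claisen–Schmidt condensation of **12** and **5**, then MOM removal. All carbon skeletons derive from achiral resorcinol-type aldehydes and ketones and from isopropenylacetylene.
5. Ring order: the chromanone ring forms in Step 5; the cyclohexene ring forms in Step 12.

Assumption (one line): the Diels–Alderase from *Morus alba* (MaDA) or a close homologue accepts the flavanone-diene **11** and delivers the natural-series trans,trans adduct. Iodination of **1** is assumed to occur at C5, para to the 2-OH and least hindered.

## Route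

**Step 1**
Reactants: **1** 2,4-dihydroxybenzaldehyde
Product: **2** 2,4-dihydroxy-5-iodobenzaldehyde
Conditions: NIS (1.05 equiv), MeCN, 0 °C → 25 °C, 4 h
Reagents that add atoms: N-iodosuccinimide, O=C1CCC(=O)N1I
Why: Electrophilic aromatic iodination goes to C5 (para to 2-OH, ortho to 4-OH, unhindered), the most activated site of the resorcinol ring. This puts the handle for the diene at the position required by the target.

**Step 2**
Reactants: **2**
Product: **3** 5-iodo-2,4-bis(methoxymethoxy)benzaldehyde
Conditions: NaH (2.5 equiv), then MOMCl (2.5 equiv), THF/DMF 4:1, 0 °C → 25 °C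
Reagents that add atoms: MOMCl, COCCl
Why: Williamson-type O-alkylation of the phenoxides gives base-stable acetals. NaH is needed because the 2-OH is chelated to the CHO. The MOM groups also survive the Claisen–Schmidt, oxa-Michael and Stille steps.

**Step 3**
Reactants: **4** 2,4-dihydroxyacetophenone
Product: **5** 1-[2-hydroxy-4-(methoxymethoxy)phenyl]ethan-1-one
Conditions: MOMCl (1.1 equiv), i-Pr2NEt (1.5 equiv), CH2Cl2, 0 °C → 25 °C
Reagents that add atoms: MOMCl, COCCl
Why: The 4-OH is more acidic and more accessible than the carbonyl-chelated 2-OH, so alkylation is regioselective. The free 2′-OH is kept as the nucleophile for the later ring closure.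

**Step 4**
Reactants: **3**, **5**
Product: **6** (E)-1-[2-hydroxy-4-(MOMO)phenyl]-3-[5-iodo-2,4-bis(MOMO)phenyl]prop-2-en-1-one
Conditions: 50% aq. KOH (8 equiv), EtOH, 0 → 25 °C, 36 h; then quench to pH 6 (aq. NH4Cl) at 0 °C
Reagents that add atoms: none
Why: Claisen–Schmidt (aldol condensation) gives the thermodynamically preferred E-enone. Any racemic flavanone formed under basic conditions is removed by chromatography or recrystallisation so it cannot erode ee in Step 5.

**Step 5**
Reactants: **6**
Product: **7** (2S)-7-(MOMO)-2-[5-iodo-2,4-bis(MOMO)phenyl]chroman-4-one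
Conditions: quinine- or quinidine-derived bifunctional squaramide (10 mol %, the pseudoenantiomer that gives (2S)-**7**), toluene (0.02 M), 25 °C, 72 h; recover and recycle unreacted **6**
Reagents that add atoms: none (isomerisation)
Why: Catalytic enantioselective intramolecular oxa-Michael addition. The squaramide NH groups bind the enone carbonyl and the quinuclidine base orients and deprotonates the 2′-OH, so phenoxide adds to one enone face and sets C2 as S. This is the first stereocenter. Enantiomeric excess is checked by chiral HPLC, with recrystallisation or preparative chiral HPLC to upgrade if it is below 97%.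

**Step 6**
Reactants: **8** 2-methylbut-1-en-3-yne (isopropenylacetylene)
Product: **9** (E)-tributyl(3-methylbuta-1,3-dien-1-yl)stannane
Conditions: Pd(PPh3)2Cl2 (1 mol %), Bu3SnH (1.0 equiv), THF, 0 → 25 °C, dark
Reagents that add atoms: tributyltin hydride, CCCC[SnH](CCCC)CCCC
Why: Pd-catalysed hydrostannation adds Sn–H across the alkyne only (syn, terminal Sn), giving the E-dienylstannane with the 1,1-disubstituted alkene intact.

**Step 7**
Reactants: **7**, **9**
Product: **10** (2S)-7-(MOMO)-2-[2,4-bis(MOMO)-5-((E)-3-methylbuta-1,3-dien-1-yl)phenyl]chroman-4-one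
Conditions: Pd(PPh3)4 (5 mol %), CuI (10 mol %), BHT (5 mol %), DMF, 45 °C, 6 h, dark; aq. KF work-up
Reagents that add atoms: none (**9** is the coupling partner)
Why: Stille coupling is neutral and retentive for alkene geometry, so the (E)-diene is installed and the base-sensitive C2 stereocenter is not epimerised. BHT suppresses diene polymerisation.

**Step 8**
Reactants: **10**
Product: **11** (2S)-7,2′,4′-trihydroxy-5′-[(E)-3-methylbuta-1,3-dien-1-yl]flavanone
Conditions: TMSOTf (6 equiv), 2,2′-bipyridyl (9 equiv), MeCN, 0 → 25 °C, 4 h; then pH 7 phosphate buffer, 25 °C; argon, dark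
Reagents that add atoms: none
Why: TMSOTf/bipyridyl cleaves aromatic MOM acetals via pyridinium intermediates under buffered, essentially non-acidic conditions. This avoids protonation of the electron-rich aryl diene (which would give 2,2-dimethylchromene) and avoids ring-opening of the flavanone. The product is purified quickly and stored under argon at −20 °C with BHT.

**Step 9**
Reactants: **1** 2,4-dihydroxybenzaldehyde
Product: **12** 2,4-bis(methoxymethoxy)benzaldehyde
Conditions: NaH (2.5 equiv), then MOMCl (2.5 equiv), THF/DMF 4:1, 0 → 25 °C
Reagents that add atoms: MOMCl, COCCl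
Why: Same protection logic as Step 2. The electron-rich aldehyde is still a competent electrophile, and the free phenols are masked so they do not quench the Claisen–Schmidt base.

**Step 10**
Reactants: **12**, **5**
Product: **13** (E)-1-[2-hydroxy-4-(MOMO)phenyl]-3-[2,4-bis(MOMO)phenyl]prop-2-en-1-one
Conditions: 50% aq. KOH (8 equiv), EtOH, 0 → 25 °C, 36 h; quench to pH 6
Reagents that add atoms: none
Why: Claisen–Schmidt condensation as in Step 4, giving the E-chalcone. The product is achiral, so no stereochemical issue arises.

**Step 11**
Reactants: **13**
Product: **14** morachalcone A, (E)-2,4,2′,4′-tetrahydroxychalcone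
Conditions: TMSOTf (6 equiv), 2,2′-bipyridyl (9 equiv), MeCN, 0 → 25 °C, 4 h; then pH 7 phosphate buffer
Reagents that add atoms: none
Why: Buffered, non-acidic MOM cleavage avoids acid-promoted chalcone → flavanone cyclisation. It leaves the free polyphenol dienophile needed by the enzyme.

**Step 12**
Reactants: **11** (1 equiv), **14** (3 equiv)
Product: **15** guangsangon N
Conditions: recombinant MaDA (Diels–Alderase, pericyclase, FAD-bound), 50 mM sodium phosphate pH 6.8, 5% DMSO, 30 °C, 16 h, argon, dark; EtOAc extraction, then preparative HPLC
Reagents that add atoms: none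
Why: A Diels–Alderase catalyses the intermolecular normal-demand [4+2]. The active site holds the s-cis diene and the s-cis enone so that the aryl groups are oriented endo and the aroyl group exo. This gives the required regiochemistry (aroyl carbon bonded to the aryl-bearing diene terminus), the trans,trans relative configuration (Ar1 and Ar3 cis, aroyl trans to both) and one absolute configuration. The thermal background at 30 °C is slow and would give mixtures of diastereomers. Excess **14** outcompetes diene self-reaction, and C2 of the flavanone is untouched.

## Compound list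

| # | Name | SMILES | Role |
|---|---|---|---|
| 1 | 2,4-dihydroxybenzaldehyde | O=Cc1ccc(O)cc1O | starting material |
| 2 | 2,4-dihydroxy-5-iodobenzaldehyde | O=Cc1cc(I)c(O)cc1O | intermediate |
| 3 | 5-iodo-2,4-bis(MOMO)benzaldehyde | COCOc1cc(OCOC)c(I)cc1C=O | intermediate |
| 4 | 2,4-dihydroxyacetophenone | CC(=O)c1ccc(O)cc1O | starting material |
| 5 | 2-hydroxy-4-(MOMO)acetophenone | CC(=O)c1ccc(OCOC)cc1O | intermediate |
| 6 | iodo-chalcone, tris-MOM, 2′-OH free | COCOc1ccc(C(=O)/C=C/c2cc(I)c(OCOC)cc2OCOC)c(O)c1 | intermediate |
| 7 | (2S)-5′-iodoflavanone, tris-MOM | COCOc1cc(OCOC)c(I)cc1[C@@H]1CC(=O)c2ccc(OCOC)cc2O1 | intermediate |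
| 8 | 2-methylbut-1-en-3-yne | C=C(C)C#C | starting material |
| 9 | (E)-tributyl(3-methylbuta-1,3-dienyl)stannane | CCCC[Sn](CCCC)(CCCC)/C=C/C(C)=C | intermediate |
| 10 | (2S)-dienyl-flavanone, tris-MOM | COCOc1cc(OCOC)c(/C=C/C(C)=C)cc1[C@@H]1CC(=O)c2ccc(OCOC)cc2O1 | intermediate |
| 11 | (2S)-7,2′,4′-trihydroxy-5′-dienylflavanone | Oc1cc(O)c(/C=C/C(C)=C)cc1[C@@H]1CC(=O)c2ccc(O)cc2O1 | intermediate |
| 12 | 2,4-bis(MOMO)benzaldehyde | COCOc1ccc(C=O)c(OCOC)c1 | intermediate |
| 13 | tris-MOM 2′-hydroxychalcone | COCOc1ccc(/C=C/C(=O)c2ccc(OCOC)cc2O)c(OCOC)c1 | intermediate |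
| 14 | morachalcone A | O=C(/C=C/c1ccc(O)cc1O)c1ccc(O)cc1O | intermediate (dienophile) |
| 15 | guangsangon N | CC1=C[C@@H](c2cc([C@@H]3CC(=O)c4ccc(O)cc4O3)c(O)cc2O)[C@H](C(=O)c2ccc(O)cc2O)[C@@H](c2ccc(O)cc2O)C1 | target |

## Totals
- Total steps: 12.
- Longest linear sequence: 7 steps (Steps 1, 2, 4, 5, 7, 8, 12).

## Three steps most likely to fail
1. **Step 12 (enzymatic Diels–Alder).** The enzyme may not accept the flavanone-bearing diene, or may give the wrong diastereomer. Fallback: a chemical biomimetic asymmetric Diels–Alder of silyl-protected **11** and protected **14** with a chiral ligand–boron or Cu(II)–box Lewis acid, followed by global desilylation.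
2. **Step 5 (organocatalytic oxa-Michael).** Conversion is limited by the chalcone/flavanone equilibrium, and ee may be modest because the cyclisation is reversible. Fallback: remove the MOM groups from **6** and cyclise the free iodochalcone with chalcone isomerase (an isomerase that gives (2S)-flavanones), then re-protect as the tris-MOM ether **7**.
3. **Step 8 (MOM removal in the presence of the aryl diene and C2 stereocenter).** Possible problems are diene cyclisation, formaldehyde side reactions on the resorcinol rings, or partial racemisation. Fallback: change the protecting-group strategy. Remove the MOM groups at the stage of **7**, per-silylate with TBSCl/imidazole, run the Stille coupling, then deprotect with buffered TBAF/AcOH at 0 °C.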